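**Plan**

- Locants: C1 (CH–O-ester), C2, C3 (angular C–CH3), C4, C5, C6 (CH–iPr), C7 (fusion C–OH), C8, C9, C10 (C(CH3)OH); ring A is C3–C7 (five-membered), ring B is C1, C2, C3, C7, C8, C9, C10 (seven-membered). In ring B the oxygenated C1 lies next to the methyl-bearing C10, a masked 2-methylcycloheptanone, which is what results when a CH(CH3) carbon is slipped between the carbonyl and an alpha-carbon of a cyclohexanone.
- Cuts: the ester C–O; both ring B oxygens back through a C1,C10-oxirane to the C1=C10 alkene and the C1 ketone; then C9–C10 (ring B shrinks to a six-membered ketone carrying CH(CH3)CO2H at C1); C8–C9 and C7–C8 (enolate/oxirane, ylide); C2–C3 (enolate alkylation).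
- Forward: ring A from (S)-limonene by ozonolysis and aldol ring contraction; the six-membered ring by enolate opening of a C7 spiro-oxirane (cis-hydrindane); ring B by anodic decarboxylative enlargement of that ring; then C1/C10 oxygenation and acylation.
- Stereochemistry: C6 from (S)-limonene; C3 by alkylation anti to the isopropyl group; C7 by ylide attack anti to it; C1 and C10 by epoxidation directed by the C7 hydroxyl and inversion at C10 on hydrolysis.

Key step: step 11

Remark: 18 (C1, C10) and 19 (C10) are expected as epimer mixtures and are carried on as such, because these centres are destroyed in steps 11 and 12; their SMILES leave them open. The locants C1–C10 in the text are those defined above, while systematic names carry their own numbering.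

Step 1
Reactants: 1 (S)-limonene
Product: 2 (4S)-1-methyl-4-(propan-2-yl)cyclohex-1-ene
Conditions: H2 (1 atm), RhCl(PPh3)3 (cat.), toluene, rt
Reagents that add atoms: none
Why: Homogeneous hydrogenation with RhCl(PPh3)3 should reduce the unhindered 1,1-disubstituted isopropenyl alkene far faster than the trisubstituted ring alkene, and the stereocentre (later C6) is not touched.

Step 2
Reactants: 2 (4S)-1-methyl-4-(propan-2-yl)cyclohex-1-ene
Product: 4 (3S)-6-oxo-3-(propan-2-yl)heptanal, via secondary ozonide 3 (not isolated)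
Conditions: O3, CH2Cl2, −78 °C; then PPh3, −78 °C → rt
Reagents that add atoms: ozone, [O-][O+]=O
Why: Ozonolysis (Criegee mechanism) with reductive cleavage of the ozonide opens the ring alkene to the 1,6-keto aldehyde, whose stereocentre is beta to the aldehyde and cannot epimerise.

Step 3
Reactants: 4 (3S)-6-oxo-3-(propan-2-yl)heptanal
Product: 5 (5R)-2-methyl-5-(propan-2-yl)cyclopent-1-ene-1-carbaldehyde
Conditions: piperidine (cat.), AcOH (cat.), toluene, reflux (Dean–Stark)
Reagents that add atoms: none
Why: Amine-catalysed intramolecular aldol condensation, in which the enamine of the aldehyde adds to the methyl ketone (5-(enolexo)-exo-trig) and dehydration gives the tetrasubstituted enal, should close ring A without touching the isopropyl-bearing centre.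

Step 4
Reactants: 5 (5R)-2-methyl-5-(propan-2-yl)cyclopent-1-ene-1-carbaldehyde
Product: 6 (5R)-2-methyl-5-(propan-2-yl)cyclopent-1-en-1-yl formate
Conditions: mCPBA (1.0 equiv), Na2HPO4, CH2Cl2, 0 °C
Reagents that add atoms: 3-chloroperoxybenzoic acid (mCPBA), O=C(OO)c1cccc(Cl)c1
Why: Baeyer–Villiger oxidation of a conjugated aldehyde, in which the electron-rich alkenyl group migrates in the Criegee adduct, should insert oxygen between the future C7 and the formyl carbon and leave the enol double bond on the methyl-bearing side.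

Step 5
Reactants: 6 (5R)-2-methyl-5-(propan-2-yl)cyclopent-1-en-1-yl formate; 7 3-chloro-2-methylprop-1-ene
Product: 9 (2R,5R)-2-methyl-2-(2-methylprop-2-en-1-yl)-5-(propan-2-yl)cyclopentan-1-one, via lithium enolate 8 (not isolated)
Conditions: MeLi (2 equiv), THF, 0 °C; then 7, DMPU, −40 °C → rt; H2O
Reagents that add atoms: none
Why: Cleavage of the enol ester by MeLi (the second equivalent traps the acetaldehyde released) gives the regiodefined tetrasubstituted lithium enolate, and its SN2 C-alkylation by the allylic chloride on the face anti to the C6 isopropyl group should set the quaternary C3 with methyl cis to isopropyl.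

Step 6
Reactants: 9 (2R,5R)-2-methyl-2-(2-methylprop-2-en-1-yl)-5-(propan-2-yl)cyclopentan-1-one
Product: 10 (3S,4R,7R)-4-methyl-4-(2-methylprop-2-en-1-yl)-7-(propan-2-yl)-1-oxaspiro[2.4]heptane
Conditions: Me3S+ I−, n-BuLi, THF, −10 °C; then 9, −10 °C → rt
Reagents that add atoms: trimethylsulfonium iodide, C[S+](C)C.[I-]
Why: In this Corey–Chaykovsky epoxidation dimethylsulfonium methylide should add irreversibly to the C7 carbonyl from the face flanked by C6–H and the methallyl CH2 (anti to the isopropyl group and the C3 methyl), so that ring closure of the betaine places C8 on that face and the oxirane oxygen cis to the C3 methyl (C7 S).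

Step 7
Reactants: 10 (3S,4R,7R)-4-methyl-4-(2-methylprop-2-en-1-yl)-7-(propan-2-yl)-1-oxaspiro[2.4]heptane
Product: 12 1-[(3S,4R,7R)-4-methyl-7-(propan-2-yl)-1-oxaspiro[2.4]heptan-4-yl]propan-2-one, via terminal ozonide 11 (not isolated)
Conditions: O3, CH2Cl2, −78 °C; then PPh3, −78 °C → rt
Reagents that add atoms: ozone, [O-][O+]=O
Why: Ozonolysis of the 1,1-disubstituted alkene should give the methyl ketone (C1 carbonyl, C9 methyl), the oxirane being inert to ozone and to PPh3 at these temperatures.

Step 8
Reactants: 12 1-[(3S,4R,7R)-4-methyl-7-(propan-2-yl)-1-oxaspiro[2.4]heptan-4-yl]propan-2-one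
Product: 14 (1R,3aR,7aS)-7a-hydroxy-3a-methyl-1-(propan-2-yl)octahydro-5H-inden-5-one, via lithium enolate 13 (not isolated)
Conditions: LiN(iPr)2, THF, −78 °C → rt; H2O
Reagents that add atoms: none
Why: Kinetic deprotonation should occur at the methyl group C9 and not at the neopentylic C2, and the enolate then opens the oxirane at its unsubstituted carbon C8 (intramolecular enolate alkylation, 6-(enolendo)-exo-tet, attack at the quaternary C7 being excluded); because C8 and the acetonyl arm are cis on ring A the new six-membered ring is cis-fused and C7 keeps its oxygen and configuration.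

Step 9
Reactants: 14 (1R,3aR,7aS)-7a-hydroxy-3a-methyl-1-(propan-2-yl)octahydro-5H-inden-5-one
Product: 15 (1R,3aR,7aS)-3a-methyl-1-(propan-2-yl)-7a-[(triethylsilyl)oxy]octahydro-5H-inden-5-one
Conditions: Et3SiOTf, 2,6-lutidine, CH2Cl2, −78 → 0 °C
Reagents that add atoms: triethylsilyl trifluoromethanesulfonate, CC[Si](CC)(CC)OS(=O)(=O)C(F)(F)F
Why: Silyl triflate with a hindered pyridine base silylates even a tertiary alcohol, which shields the C7 oxygen from the base of step 10, from the cation of step 11 and from Tf2O in step 12.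

Step 10
Reactants: 15 (1R,3aR,7aS)-3a-methyl-1-(propan-2-yl)-7a-[(triethylsilyl)oxy]octahydro-5H-inden-5-one; 16 propanoic acid
Product: 18 2-[(1R,3aR,7aS)-5-hydroxy-3a-methyl-1-(propan-2-yl)-7a-[(triethylsilyl)oxy]octahydro-1H-inden-5-yl]propanoic acid (epimers at C1 and C10), via dilithium enediolate 17 (not isolated)
Conditions: 16, LiN(iPr)2 (2.1 equiv), THF, 0 °C → rt; then 15, −78 → 0 °C; cold dil. HCl (pH 3)
Reagents that add atoms: none
Why: Aldol-type addition of the carboxylic acid dianion to the unhindered C1 ketone should give the beta-hydroxy acid in one operation, the uncontrolled new centres C1 and C10 being of no consequence.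

Step 11
Reactants: 18 2-[(1R,3aR,7aS)-5-hydroxy-3a-methyl-1-(propan-2-yl)-7a-[(triethylsilyl)oxy]octahydro-1H-inden-5-yl]propanoic acid
Product: 19 (1R,3aR,8aS)-3a,6-dimethyl-1-(propan-2-yl)-8a-[(triethylsilyl)oxy]octahydroazulen-5(1H)-one (C10 epimers)
Conditions: graphite anode, Pt cathode, undivided cell, constant current, MeOH, NaOMe (0.2 equiv), 0–10 °C
Reagents that add atoms: none
Why: The carboxylate of 18 is oxidised at the carbon anode by two electrons with loss of CO2 (non-Kolbe, Hofer–Moest pathway), which leaves a secondary cation at C10 next to the carbinol carbon C1. A semipinacol 1,2-shift then moves C9 from C1 to C10 while the C1 hydroxyl collapses to the ketone, the behaviour known for anodic oxidation of beta-hydroxy carboxylic acids to one-carbon-enlarged ketones. Ring B is therefore not closed by a cyclisation but arises by enlargement of the six-membered ring (C1, C2, C3, C7, C8, C9) to the seven-membered one through the new C9–C10 bond. The only stereocentre formed, C10, is alpha to the ketone, uncontrolled and irrelevant because step 12 flattens it, and C3, C6 and C7 take no part. The step needs migration of C9 and not of C2, which should be favoured because C2 is neopentylic and its bridged transition state would press the C10 methyl against the quaternary C3; it also needs the cation to escape capture by oxygen, which the silyl ether at C7 and the fast hydroxyl-assisted shift should secure.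

Step 12
Reactants: 19 (1R,3aR,8aS)-3a,6-dimethyl-1-(propan-2-yl)-8a-[(triethylsilyl)oxy]octahydroazulen-5(1H)-one
Product: 20 (1R,3aR,8aS)-3a,6-dimethyl-1-(propan-2-yl)-8a-[(triethylsilyl)oxy]-1,2,3,3a,4,7,8,8a-octahydroazulen-5-yl trifluoromethanesulfonate
Conditions: Tf2O, 2,6-di-tert-butyl-4-methylpyridine, CH2Cl2, 0 °C → rt
Reagents that add atoms: trifluoromethanesulfonic anhydride, O=S(=O)(OS(=O)(=O)C(F)(F)F)C(F)(F)F
Why: O-Triflation of the ketone and proton loss under equilibrating conditions should give the more substituted (thermodynamic) enol triflate C1=C10, the alternative toward C2 being less substituted and neopentylic, and both C10 epimers converge.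

Step 13
Reactants: 20 (1R,3aR,8aS)-3a,6-dimethyl-1-(propan-2-yl)-8a-[(triethylsilyl)oxy]-1,2,3,3a,4,7,8,8a-octahydroazulen-5-yl trifluoromethanesulfonate
Product: 21 triethyl{[(3R,3aS,8aR)-6,8a-dimethyl-3-(propan-2-yl)-2,3,4,5,8,8a-hexahydroazulen-3a(1H)-yl]oxy}silane
Conditions: Pd(OAc)2 (cat.), PPh3, HCO2H, n-Bu3N, DMF, 60 °C
Reagents that add atoms: none
Why: In this palladium-catalysed formate reduction of an enol triflate, oxidative addition to zerovalent palladium, exchange of triflate for formate, loss of CO2 and reductive elimination of the C1–H bond should leave the C1=C10 double bond where it is.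

Step 14
Reactants: 21 triethyl{[(3R,3aS,8aR)-6,8a-dimethyl-3-(propan-2-yl)-2,3,4,5,8,8a-hexahydroazulen-3a(1H)-yl]oxy}silane
Product: 22 (3R,3aS,8aR)-6,8a-dimethyl-3-(propan-2-yl)-2,3,4,5,8,8a-hexahydroazulen-3a(1H)-ol
Conditions: Bu4NF, THF, rt → 50 °C; H2O
Reagents that add atoms: none
Why: Fluoride-induced cleavage of the Si–O bond frees the C7 hydroxyl needed as directing group, and the alkene and stereocentres are inert to it.

Step 15
Reactants: 22 (3R,3aS,8aR)-6,8a-dimethyl-3-(propan-2-yl)-2,3,4,5,8,8a-hexahydroazulen-3a(1H)-ol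
Product: 23 (3R,3aS,6S,7R,8aR)-6,7-epoxy-6,8a-dimethyl-3-(propan-2-yl)decahydroazulen-3a-ol
Conditions: VO(acac)2 (cat.), t-BuOOH, CH2Cl2, 0 °C → rt
Reagents that add atoms: tert-butyl hydroperoxide, CC(C)(C)OO
Why: In this hydroxyl-directed epoxidation the vanadium alkoxide of the C7 hydroxyl should deliver the peroxide oxygen across ring B to the face of C1=C10 that carries this hydroxyl, which sets C1 (R) and puts the oxirane cis to the C7–OH.

Step 16
Reactants: 23 (3R,3aS,6S,7R,8aR)-6,7-epoxy-6,8a-dimethyl-3-(propan-2-yl)decahydroazulen-3a-ol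
Product: 24 (3R,3aS,6R,7R,8aR)-6,8a-dimethyl-3-(propan-2-yl)decahydroazulene-3a,6,7-triol
Conditions: HClO4 (cat.), THF–H2O, 0 °C → rt
Reagents that add atoms: water, O
Why: In this acid-catalysed epoxide hydrolysis water should attack the protonated oxirane at the tertiary C10 with inversion (borderline SN2), giving the trans-1,10-diol with C10 (R) while C1 keeps its oxygen, and the C7 hydroxyl, being cis to the oxirane, cannot reach the rear of C10 to form a transannular ether.

Step 17
Reactants: 24 (3R,3aS,6R,7R,8aR)-6,8a-dimethyl-3-(propan-2-yl)decahydroazulene-3a,6,7-triol; 25 4-methoxybenzoyl chloride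
Product: 26 (1R,3aR,5R,6R,8aS)-6,8a-dihydroxy-3a,6-dimethyl-1-(propan-2-yl)decahydroazulen-5-yl 4-methoxybenzoate (CNP0244624.1)
Conditions: 25, pyridine, DMAP (cat.), CH2Cl2, 0 °C → rt
Reagents that add atoms: none
Why: DMAP-catalysed acylation (nucleophilic acyl substitution) should take place only at the secondary C1 hydroxyl, the tertiary hydroxyls at C7 and C10 being too hindered.

**Compound list**

1 | (S)-limonene, (4S)-1-methyl-4-(prop-1-en-2-yl)cyclohex-1-ene | CC1=CC[C@H](CC1)C(=C)C | starting material
2 | (4S)-1-methyl-4-(propan-2-yl)cyclohex-1-ene | CC1=CC[C@H](CC1)C(C)C | intermediate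
3 | (4S)-1-methyl-4-(propan-2-yl)-7,8,9-trioxabicyclo[4.2.1]nonane (secondary ozonide, bridgehead diastereomers) | CC12CC[C@H](C(C)C)CC(OO1)O2 | intermediate (not isolated)
4 | (3S)-6-oxo-3-(propan-2-yl)heptanal | O=CC[C@H](CCC(C)=O)C(C)C | intermediate
5 | (5R)-2-methyl-5-(propan-2-yl)cyclopent-1-ene-1-carbaldehyde | O=CC1=C(C)CC[C@@H]1C(C)C | intermediate
6 | (5R)-2-methyl-5-(propan-2-yl)cyclopent-1-en-1-yl formate | O=COC1=C(C)CC[C@@H]1C(C)C | intermediate
7 | 3-chloro-2-methylprop-1-ene | CC(=C)CCl | starting material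
8 | lithium (5R)-2-methyl-5-(propan-2-yl)cyclopent-1-en-1-olate | [Li]OC1=C(C)CC[C@@H]1C(C)C | intermediate (not isolated)
9 | (2R,5R)-2-methyl-2-(2-methylprop-2-en-1-yl)-5-(propan-2-yl)cyclopentan-1-one | C=C(C)C[C@@]1(C)CC[C@H](C(C)C)C1=O | intermediate
10 | (3S,4R,7R)-4-methyl-4-(2-methylprop-2-en-1-yl)-7-(propan-2-yl)-1-oxaspiro[2.4]heptane | C=C(C)C[C@@]1(C)CC[C@H](C(C)C)[C@@]12CO2 | intermediate
11 | 3-methyl-3-{[(3S,4R,7R)-4-methyl-7-(propan-2-yl)-1-oxaspiro[2.4]heptan-4-yl]methyl}-1,2,4-trioxolane (ozonide, epimers at the trioxolane carbon) | CC1(OCOO1)C[C@@]2(C)CC[C@H](C(C)C)[C@@]23CO3 | intermediate (not isolated)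
12 | 1-[(3S,4R,7R)-4-methyl-7-(propan-2-yl)-1-oxaspiro[2.4]heptan-4-yl]propan-2-one | CC(=O)C[C@@]1(C)CC[C@H](C(C)C)[C@@]12CO2 | intermediate
13 | lithium 3-[(3S,4R,7R)-4-methyl-7-(propan-2-yl)-1-oxaspiro[2.4]heptan-4-yl]prop-1-en-2-olate | [Li]OC(=C)C[C@@]1(C)CC[C@H](C(C)C)[C@@]12CO2 | intermediate (not isolated)
14 | (1R,3aR,7aS)-7a-hydroxy-3a-methyl-1-(propan-2-yl)octahydro-5H-inden-5-one (cis-fused) | O=C1C[C@@]2(C)CC[C@H](C(C)C)[C@@]2(O)CC1 | intermediate
15 | (1R,3aR,7aS)-3a-methyl-1-(propan-2-yl)-7a-[(triethylsilyl)oxy]octahydro-5H-inden-5-one | O=C1C[C@@]2(C)CC[C@H](C(C)C)[C@@]2(O[Si](CC)(CC)CC)CC1 | intermediate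
16 | propanoic acid | CCC(=O)O | starting material
17 | dilithium prop-1-ene-1,1-diolate (dianion of 16) | CC=C(O[Li])O[Li] | intermediate (not isolated)
18 | 2-[(1R,3aR,7aS)-5-hydroxy-3a-methyl-1-(propan-2-yl)-7a-[(triethylsilyl)oxy]octahydro-1H-inden-5-yl]propanoic acid (epimers at C1 and C10) | CC(C(=O)O)C1(O)C[C@@]2(C)CC[C@H](C(C)C)[C@@]2(O[Si](CC)(CC)CC)CC1 | intermediate
19 | (1R,3aR,8aS)-3a,6-dimethyl-1-(propan-2-yl)-8a-[(triethylsilyl)oxy]octahydroazulen-5(1H)-one (C10 epimers) | O=C1C[C@@]2(C)CC[C@H](C(C)C)[C@@]2(O[Si](CC)(CC)CC)CCC1C | intermediate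
20 | (1R,3aR,8aS)-3a,6-dimethyl-1-(propan-2-yl)-8a-[(triethylsilyl)oxy]-1,2,3,3a,4,7,8,8a-octahydroazulen-5-yl trifluoromethanesulfonate | CC1=C(OS(=O)(=O)C(F)(F)F)C[C@@]2(C)CC[C@H](C(C)C)[C@@]2(O[Si](CC)(CC)CC)CC1 | intermediate
21 | triethyl{[(3R,3aS,8aR)-6,8a-dimethyl-3-(propan-2-yl)-2,3,4,5,8,8a-hexahydroazulen-3a(1H)-yl]oxy}silane | CC1=CC[C@@]2(C)CC[C@H](C(C)C)[C@@]2(O[Si](CC)(CC)CC)CC1 | intermediate
22 | (3R,3aS,8aR)-6,8a-dimethyl-3-(propan-2-yl)-2,3,4,5,8,8a-hexahydroazulen-3a(1H)-ol | CC1=CC[C@@]2(C)CC[C@H](C(C)C)[C@@]2(O)CC1 | intermediate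
23 | (3R,3aS,6S,7R,8aR)-6,7-epoxy-6,8a-dimethyl-3-(propan-2-yl)decahydroazulen-3a-ol (oxirane cis to the C7 hydroxyl) | C[C@@]12O[C@@H]1C[C@@]3(C)CC[C@H](C(C)C)[C@@]3(O)CC2 | intermediate
24 | (3R,3aS,6R,7R,8aR)-6,8a-dimethyl-3-(propan-2-yl)decahydroazulene-3a,6,7-triol | O[C@@H]1C[C@@]2(C)CC[C@H](C(C)C)[C@@]2(O)CC[C@@]1(C)O | intermediate
25 | 4-methoxybenzoyl chloride | COc1ccc(cc1)C(Cl)=O | starting material
26 | (1R,3aR,5R,6R,8aS)-6,8a-dihydroxy-3a,6-dimethyl-1-(propan-2-yl)decahydroazulen-5-yl 4-methoxybenzoate | COc1ccc(C(=O)O[C@@H]2C[C@@]3(C)CC[C@H](C(C)C)[C@@]3(O)CC[C@@]2(C)O)cc1 | target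

**Step count and risks**

Total step count: 17. Longest linear sequence: 17 steps (1 → 26); 7, 16 and 25 enter as purchased reagents.

Steps most likely to fail:

Step 11. The neopentylic C2 may migrate in competition with C9. The cation may also be intercepted, either by the C1 oxygen (oxirane formation) or by methanol. Either process would lower the amount of 19 and give a regioisomeric ketone that is hard to remove. The fallback fixes the site of carbon insertion by enolate regiochemistry instead of migratory preference. It sets out from 15. Kinetic deprotonation toward C9 (LiN(iPr)2, Me3SiCl, THF, −78 °C) should give the trimethylsilyl enol ether F1. Simmons–Smith methylenation (Et2Zn, CH2I2) would convert it into the siloxycyclopropane F2. Oxidative opening of the internal cyclopropane bond with FeCl3 in DMF should give the ring-enlarged 7-chloro ketone F3. NaOAc in MeOH would eliminate HCl to the cycloheptenone F4. Reduction with Li in NH3 and trapping of the resulting C1/C10 enolate with MeI would place the methyl group at C10 and return to the route at 19.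

Step 8. The lithium enolate may attack the oxirane sluggishly or through oxygen. The closure also inherits any shortfall in facial control or any C6 epimerisation from the ylide addition of step 6. The fallback builds C8 as a carbonyl carbon and closes the ring by aldol condensation; it sets out from 9 and bypasses steps 6 to 8. Addition of CH2=CHMgBr with CeCl3 (THF, −78 °C), again anti to the isopropyl group, should give the vinyl carbinol F5. Ozonolysis of both alkenes (O3, then PPh3) would give the hydroxy keto aldehyde F6. Aldol condensation of the methyl ketone onto the aldehyde (KOH, MeOH) should give the cis-fused hydroxy enone F7. Hydrogenation (H2, Pd/C, EtOAc) returns to the route at 14.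

Step 15. Delivery of the peroxide from the remote tertiary hydroxyl across ring B may be weak, so that facial selectivity is poor or the oxirane forms mainly on the face away from the C7 oxygen. The fallback uses that opposite face together with the opposite regiochemistry of opening; it sets out from 21, where the directing group is still masked. mCPBA (NaHCO3, CH2Cl2) should epoxidise anti to the bulky silyloxy group and give the epoxide F8. Hot KOH in DMSO–H2O (about 110 °C) would open it at the secondary C1 with inversion (SN2) to give the diol silyl ether F9, which has the C1/C10 configuration of the route. Bu4NF would then remove the silyl group and return to the route at 24.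

**Further compounds**

F1 | step 11 | (1R,3aR,7aS)-3a-methyl-1-(propan-2-yl)-7a-[(triethylsilyl)oxy]-5-[(trimethylsilyl)oxy]-2,3,3a,4,7,7a-hexahydro-1H-indene | C[Si](C)(C)OC1=CC[C@]2(O[Si](CC)(CC)CC)[C@@H](C(C)C)CC[C@]2(C)C1
F2 | step 11 | siloxycyclopropane, CH2 adduct across C1=C9 of F1 (cyclopropane diastereomers) | C[Si](C)(C)OC13C[C@@]2(C)CC[C@H](C(C)C)[C@@]2(O[Si](CC)(CC)CC)CC1C3
F3 | step 11 | (1R,3aR,8aS)-7-chloro-3a-methyl-1-(propan-2-yl)-8a-[(triethylsilyl)oxy]octahydroazulen-5(1H)-one (epimers at the chlorine-bearing carbon) | O=C1C[C@@]2(C)CC[C@H](C(C)C)[C@@]2(O[Si](CC)(CC)CC)CC(Cl)C1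
F4 | step 11 | (1R,3aR,8aS)-3a-methyl-1-(propan-2-yl)-8a-[(triethylsilyl)oxy]-2,3,3a,4,8,8a-hexahydroazulen-5(1H)-one | O=C1C[C@@]2(C)CC[C@H](C(C)C)[C@@]2(O[Si](CC)(CC)CC)CC=C1
F5 | step 8 | (1S,2R,5R)-1-ethenyl-2-methyl-2-(2-methylprop-2-en-1-yl)-5-(propan-2-yl)cyclopentan-1-ol | C=C(C)C[C@@]1(C)CC[C@H](C(C)C)[C@@]1(O)C=C
F6 | step 8 | (1S,2R,5R)-1-hydroxy-2-methyl-2-(2-oxopropyl)-5-(propan-2-yl)cyclopentane-1-carbaldehyde | CC(=O)C[C@@]1(C)CC[C@H](C(C)C)[C@@]1(O)C=O
F7 | step 8 | (1R,3aR,7aS)-7a-hydroxy-3a-methyl-1-(propan-2-yl)-1,2,3,3a,4,7a-hexahydro-5H-inden-5-one | O=C1C[C@@]2(C)CC[C@H](C(C)C)[C@@]2(O)C=C1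
F8 | step 15 | triethylsilyl ether of the C1,C10-epoxide with the oxirane oxygen trans to the C7 oxygen | C[C@]12O[C@H]1C[C@@]3(C)CC[C@H](C(C)C)[C@@]3(O[Si](CC)(CC)CC)CC2
F9 | step 15 | (1R,3aR,5R,6R,8aS)-3a,6-dimethyl-1-(propan-2-yl)-8a-[(triethylsilyl)oxy]decahydroazulene-5,6-diol | O[C@@H]1C[C@@]2(C)CC[C@H](C(C)C)[C@@]2(O[Si](CC)(CC)CC)CC[C@@]1(C)O
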